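## Analysis of the target

The target is a flavone, a 2-aryl-4H-chromen-4-one in which the benzo ring A (C4a, C5, C6, C7, C8, C8a) is fused to the pyranone ring C (O1, C2, C3, C4), and C2 carries ring B, a 4,5-dihydroxy-2-methoxyphenyl group. It has no stereocentre, so the problem is purely constitutional: of eight oxygen substituents, four must end as methyl ethers (C3, C6, C8, C2') and four as free hydroxyls (C5, C7, C4', C5'). Ring A is hexasubstituted, with oxygen on the five contiguous carbons C5 to C8a in an alternating hydroxyl/methoxy pattern and a carbon substituent only at C4a. About the C7···C4a axis ring A is locally symmetric (C6 and C8 both methoxy, C5 and C8a both phenolic oxygens), so only three kinds of ring A oxygen must be told apart. The free compound is a catechol and a very electron-rich polyphenol, prone to air oxidation and to over-dealkylation, so the hydroxyls stay masked to the last step and the masks must come off without loss of the four methyl ethers. The difficulty is the differentiated pentaoxygenation of ring A, not any single bond. The strategy rests on one feature: C6, C7, C8 and C8a are contiguous and each bears oxygen, like the four carbons of a squaric acid diester, while C4a (the only ring A carbon without oxygen) and C5 correspond to a 2-alkoxyvinyl unit, so that a 4-(2-alkoxyvinyl)cyclobutenone can be expanded thermally to ring A with every oxygen in place and individually labelled.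

## Retrosynthetic reasoning

**22 from 21.** The last disconnection cuts four O–alkyl bonds: the two benzyl ethers of ring B, the isopropyl ether at O7 and the ethyl ether at O5. Each is more labile towards a boron trihalide than an unassisted aryl methyl ether: benzyl and isopropyl ionise, and the 5-ethoxy group lies peri to the C4 carbonyl and is cleaved through a chelate. The forward step must remove these four and leave the four methyl ethers.

**21 from 19.** Ring C is cut at O1–C2 (cyclodehydration) and C2–C3 (acyl migration), which leads through the diketone 20 to the aryl ester 19. The 3-methoxy group then arrives on the methylene carbon of the ketone and C3 needs no later oxidation. An oxidative closure of an enone precursor is avoided because a 5-alkoxy substituent tends to steer such closures towards the five-membered ring. Ester 19 is cut at its O–C(=O) bond into the hydroxy ketone 14 and the ring B acid 17, activated as 18.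

**14 from 10 and 11.** The C4a–C4 bond is cut. C4a carries the only hydrogen of ring A and lies between two oxygens, so it is the natural site for a directed metalation (aryllithium 12) and acylation by the amide 11. This is acid-free. An electrophilic acylation under strong Lewis acids would endanger the C7 ether. For that reason O7 is masked as an isopropyl ether and O8a as a methoxymethyl ether, which is a good directing group, in place of more acid-labile or non-directing masks. The ketone 13 is unmasked to 14 in the same operation.

**10 from 9.** The O6–CH3 bond is cut. Phenol 9 has a single free hydroxyl, at C6, so the methylation needs no selectivity.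

**9 from 6 (key disconnection).** The C5–C6 bond is cut and C6 is reconnected to C8a in a four-membered ring. In the forward sense the cyclobutenone 6 opens to the dienylketene 7, which closes to the dienone 8 and aromatises. All five C–O bonds of ring A are thus taken from preformed C–O bonds, and each oxygen emerges differently substituted: hydroxyl at C6, isopropyl ether at C7, methyl ether at C8, methoxymethyl ether at C8a and ethyl ether at C5.

**6 from 5.** The C8–O alkyl group is changed from isopropyl back to methyl by base-catalysed vinylogous transesterification. This repairs the one weak point of a squarate approach. A squarate carrying one small and one bulky ester group would leave the site of vinyl addition to a contest between two nearly equal vinylogous-ester carbonyls. The bulky group lies in the ring plane and is, if anything, the better donor, so neither sterics nor electronics can be trusted. In 5 the two isopropoxy groups are chemically distinct: only the one at C3 of the cyclobutenone (future C8) sits on the β-carbon of the enone and can be exchanged by addition–elimination. The oxygen pattern of 6 is therefore set by mechanism.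

**5 from 1 and 2.** The C4a–C8a bond is cut. The symmetric squarate 2 takes the vinyllithium 3 (from bromide 1) at either carbonyl with the same result, and the alkoxide 4 is capped as its methoxymethyl ether.

**17 from 15.** The C2'–O bond of the ring B acid is cut back to the bromo acid 16, and this to the acid 15. The carboxyl group directs both the bromination site and the copper-mediated substitution.

## Alternatives that were turned down

Alternative 1: quinoketene–enamine annulation of ring C.
- Disconnection: C4–C3 and O1–C2. The partners would be the ring A salicylate acetonide 5,7-bis(benzyloxy)-6,8-dimethoxy-2,2-dimethyl-4H-1,3-benzodioxin-4-one A2 and the enamine 4-{1-[4,5-bis(benzyloxy)-2-methoxyphenyl]-2-methoxyethenyl}morpholine A3.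
- Forward key step: heat or light makes A2 lose its ketal carbonyl component and leaves the quinoketene 3,5-bis(benzyloxy)-2,4-dimethoxy-6-(oxomethylidene)cyclohexa-2,4-dien-1-one A4. Enamine A3 captures A4 in a (4+2) sense, and loss of the amine aromatises ring C to 5,7-bis(benzyloxy)-2-[4,5-bis(benzyloxy)-2-methoxyphenyl]-3,6,8-trimethoxy-4H-chromen-4-one A1.
- For: it is convergent and neutral, and it installs the 3-methoxy group directly. In A1 all four hydroxyls are benzyl ethers, so A1 would be unmasked by one hydrogenolysis. On this point it is stronger than the chosen route, which needs a Lewis-acid dealkylation.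
- Against: A2 is a hexasubstituted, pentaoxygenated salicylate, so the real problem (ring A) is moved into a building block that needs its own long synthesis. A4 forms only at high temperature or under irradiation, where dimerisation and capture by adventitious nucleophiles compete. A3 is a hindered, tetrasubstituted enamine.
- Comparison: the chosen strategy is less convergent in ring C but builds the ring A oxygenation from a purchasable squarate, with every oxygen differentiated by mechanism.

Alternative 2: ring A by double Claisen condensation of two oxygenated chains.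
- Disconnection: C6–C7 and C4a–C8a.
- Forward key step: the bis(silyl enol ether) 1,4-dimethoxy-1,3-bis(trimethylsilyloxy)buta-1,3-diene A6 is C-acylated twice by 2-methoxypropanedioyl dichloride A7 and closes to methyl 2,4,6-trihydroxy-3,5-dimethoxybenzoate A5.
- For: ring A, both of its methoxy groups and the C4 carbon come from two small acyclic pieces in one step. The local symmetry of ring A is used fully, so A5 needs no protecting-group differentiation. In step count for ring A it is stronger than the chosen route.
- Against: A7 is an α-alkoxy malonyl chloride, prone to ketene formation. Dienes of the type of A6 tend to react with malonyl chlorides at oxygen in the second acylation and close to six-membered lactones, so two C-acylations of A6, one at a methoxy-bearing carbon, are doubtful. A5 is a triply hydrogen-bonded, hexasubstituted ester and a poor electrophile. Extending its ester carbon by the methoxymethyl unit needed for C3 would bring protecting groups back.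
- Comparison: the chosen key step is pericyclic and its regiochemistry is fixed by constitution, not by a C- versus O-acylation preference.

Alternative 3: Mentzer annulation on the symmetric triol.
- Disconnection: C4a–C4 and O1–C2.
- Forward key step: 2,4-dimethoxybenzene-1,3,5-triol A9 and ethyl 3-[4,5-bis(benzyloxy)-2-methoxyphenyl]-2-methoxy-3-oxopropanoate A10 are fused without solvent, or in a strongly dehydrating sulfonic acid medium, to give 2-[4,5-bis(benzyloxy)-2-methoxyphenyl]-5,7-dihydroxy-3,6,8-trimethoxy-4H-chromen-4-one A8.
- For: it is the shortest route. The symmetry of A9 removes any regiochemical question in ring closure, and A8 is one hydrogenolysis away from the target. In step economy it is clearly stronger than the chosen route.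
- Against: the thermal variant needs temperatures at which the benzyl ethers of A10 and the air-sensitive A9 are at risk. The acidic variant cleaves benzyl ethers and opens the competing closure through the ketone carbonyl, which would put the aryl group on C4 of a 2-pyranone ring in place of A8. A10 is a hindered α-substituted ketoester with an ortho-methoxyaryl ketone. A9 itself is not a simple commodity; making it is again the ring A problem.
- Comparison: the chosen strategy gives mild conditions throughout and a ring A made with control over each oxygen, at the price of more steps.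

Key step: step 3

## Route

Remark on the chemistry: flavone locants (C4a, C5 to C8, C8a, primes for ring B) are used for the corresponding atoms of all intermediates. Compounds 4, 5, 6 and 8 are racemic; their single stereocentre is lost in step 3.

Step 1
Reactants: 1 (Z)-1-bromo-2-ethoxyethene; 2 3,4-di(propan-2-yloxy)cyclobut-3-ene-1,2-dione (diisopropyl squarate)
Product: 5 4-[(Z)-2-ethoxyethenyl]-4-(methoxymethoxy)-2,3-di(propan-2-yloxy)cyclobut-2-en-1-one (racemic), via (Z)-2-ethoxyethenyllithium 3 (not isolated), via lithium cyclobutenolate adduct 4 (not isolated)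
Conditions: 1, t-BuLi (2 equiv), Et2O, −78 °C; then 2, THF, −78 °C; then MeOCH2Cl, −78 → 0 °C
Reagents that add atoms: chloromethyl methyl ether, COCCl
Why: Bromine–lithium exchange should give the configurationally stable (Z)-vinyllithium 3, which adds 1,2 to one of the two equivalent carbonyl groups of the symmetric squarate, so no site selectivity is needed. The tertiary lithium alkoxide 4 is O-alkylated by the highly electrophilic chloromethyl ether before work-up, which avoids handling the acid-sensitive hydroxy enol ether; the quaternary centre is formed as a racemate and is erased in step 3.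

Step 2
Reactants: 5 4-[(Z)-2-ethoxyethenyl]-4-(methoxymethoxy)-2,3-di(propan-2-yloxy)cyclobut-2-en-1-one
Product: 6 4-[(Z)-2-ethoxyethenyl]-3-methoxy-4-(methoxymethoxy)-2-(propan-2-yloxy)cyclobut-2-en-1-one (racemic)
Conditions: NaOMe (cat.), MeOH/THF, 0 °C → rt
Reagents that add atoms: methanol, CO
Why: Vinylogous transesterification by conjugate addition–elimination: methoxide adds to C3, the β-carbon of the enone and the only alkoxy-bearing carbon conjugated to the carbonyl, and the intermediate enolate expels isopropoxide, with methanol as solvent driving the exchange. The C2 isopropoxy group is an α-substituent with no addition–elimination pathway, so the methoxy group is placed on the future C8 by mechanism; the enol ether and the methoxymethyl ether are stable to base.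

Step 3
Reactants: 6 4-[(Z)-2-ethoxyethenyl]-3-methoxy-4-(methoxymethoxy)-2-(propan-2-yloxy)cyclobut-2-en-1-one
Product: 9 6-ethoxy-3-methoxy-4-(methoxymethoxy)-2-(propan-2-yloxy)phenol, via (3Z,5Z)-dienylketene 7 (not isolated), via cyclohexa-2,4-dienone tautomer 8 (not isolated)
Conditions: PhMe (0.02 M, degassed), 110 °C
Reagents that add atoms: none
Why: Heating should open the cyclobutenone by a thermal conrotatory four-electron electrocyclic cleavage of the C6–C8a bond (C1–C4 of 6) to the dienylketene 7; the C4 oxygen substituent is a π-donor and rotates outward, which forces the ethoxyvinyl group inward, cis to the ketene. A thermal disrotatory six-electron electrocyclisation then joins the ketene carbon (C6) to the ethoxy-bearing vinyl carbon (C5) and closes ring A as the six-membered cyclohexa-2,4-dienone 8, whose C5 hydrogen moves to oxygen to give the aromatic phenol 9. The closest known reaction type is the thermal ring expansion of squarate-derived 4-alkenyl-4-alkoxy (or hydroxy, silyloxy) cyclobutenones to hydroquinone monoethers (Moore rearrangement). The ring is closed in an electrocyclic mode in which the ketene terminus is sp-hybridised and accepts the new bond in its own plane, so the cis ethoxy group at the other terminus should be tolerated. The only stereocentre formed (C5 of 8) is transient and is removed by enolisation, and the stereocentre of 6 is destroyed on ring opening, so no stereocontrol is required. The selectivity that matters is torquoselectivity, secured by the outward preference of the methoxymethoxy donor; a ketene formed by the wrong rotation has no hydroxyl to lactonise with and can only revert to 6. The substitution pattern is fixed by constitution (free hydroxyl at C6, isopropyl ether at C7, methyl ether at C8, methoxymethyl ether at C8a, hydrogen at C4a, ethyl ether at C5), and dilute, oxygen-free conditions are chosen because 7 is an electrophile and 9 an easily oxidised phenol.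

Step 4
Reactants: 9 6-ethoxy-3-methoxy-4-(methoxymethoxy)-2-(propan-2-yloxy)phenol
Product: 10 1-ethoxy-2,4-dimethoxy-5-(methoxymethoxy)-3-(propan-2-yloxy)benzene
Conditions: MeI, K2CO3, DMF, rt
Reagents that add atoms: iodomethane, CI
Why: Williamson O-methylation of the only free hydroxyl (O6); the phenol is flanked by two alkoxy groups, hence a polar aprotic solvent. It is done at once to take the oxidation-prone phenol out of circulation.

Step 5
Reactants: 10 1-ethoxy-2,4-dimethoxy-5-(methoxymethoxy)-3-(propan-2-yloxy)benzene; 11 N,2-dimethoxy-N-methylacetamide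
Product: 14 1-[2-ethoxy-6-hydroxy-3,5-dimethoxy-4-(propan-2-yloxy)phenyl]-2-methoxyethan-1-one, via aryllithium 12 (not isolated), via methoxymethyl-protected ketone 13 (not isolated)
Conditions: n-BuLi, THF, 0 °C; then 11, −78 °C → rt; then HCl, MeOH, 45 °C
Reagents that add atoms: none
Why: Directed ortho-metalation: the single ring hydrogen (C4a) lies between the methoxymethoxy and ethoxy groups, so lithiation can occur only there. The aryllithium 12 is acylated by the Weinreb amide through a chelated tetrahedral intermediate that releases ketone 13 only on acid quench, and methanolic HCl then cleaves the acetal-type methoxymethyl ether while the isopropyl, ethyl and methyl ethers stay.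

Step 6
Reactants: 15 3,4-bis(benzyloxy)benzoic acid
Product: 16 4,5-bis(benzyloxy)-2-bromobenzoic acid
Conditions: Br2, NaOAc, AcOH, rt
Reagents that add atoms: bromine, BrBr
Why: Electrophilic aromatic bromination para to the 3-benzyloxy group (position 6 of 15), the site normally taken in 3,4-dialkoxybenzoic acids. Acetate buffers the hydrogen bromide so that the benzyl ethers are spared.

Step 7
Reactants: 16 4,5-bis(benzyloxy)-2-bromobenzoic acid
Product: 17 4,5-bis(benzyloxy)-2-methoxybenzoic acid
Conditions: NaOMe (excess), CuBr (cat.), MeOH/DMF, 90 °C; then HCl (aq)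
Reagents that add atoms: sodium methoxide, C[O-].[Na+]
Why: Copper-catalysed Ullmann-type methoxylation of an aryl bromide, accelerated by the neighbouring carboxylate (ortho effect of 2-halobenzoates). Benzyl ethers are inert to methoxide.

Step 8
Reactants: 17 4,5-bis(benzyloxy)-2-methoxybenzoic acid; 14 1-[2-ethoxy-6-hydroxy-3,5-dimethoxy-4-(propan-2-yloxy)phenyl]-2-methoxyethan-1-one
Product: 19 3-ethoxy-4,6-dimethoxy-2-(methoxyacetyl)-5-(propan-2-yloxy)phenyl 4,5-bis(benzyloxy)-2-methoxybenzoate, via aroyl chloride 18 (not isolated)
Conditions: 17, (COCl)2, DMF (cat.), CH2Cl2, 0 °C → rt; then 14, Et3N, DMAP (cat.), CH2Cl2, 0 °C → rt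
Reagents that add atoms: none
Why: Acid chloride formation under DMF catalysis, then DMAP-catalysed O-acylation of the hindered, hydrogen-bonded phenol. This forms the O1–C(=O) bond that becomes O1–C2.

Step 9
Reactants: 19 3-ethoxy-4,6-dimethoxy-2-(methoxyacetyl)-5-(propan-2-yloxy)phenyl 4,5-bis(benzyloxy)-2-methoxybenzoate
Product: 21 2-[4,5-bis(benzyloxy)-2-methoxyphenyl]-5-ethoxy-3,6,8-trimethoxy-7-(propan-2-yloxy)-4H-chromen-4-one, via 1,3-diketone 20 (not isolated)
Conditions: LiN(SiMe3)2, THF, −78 → 0 °C; HCl (aq) quench; then TsOH·H2O (cat.), PhMe, 80 °C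
Reagents that add atoms: none
Why: Baker–Venkataraman rearrangement: the ketone enolate at the methoxymethylene carbon attacks the neighbouring ester carbonyl through a six-membered transition state and transfers the aroyl group to carbon (C2–C3 bond), giving the phenolic diketone 20. Acid-catalysed cyclodehydration (O1 onto the aryl ketone carbonyl, loss of water) then closes ring C with the 3-methoxy group already in place.

Step 10
Reactants: 21 2-[4,5-bis(benzyloxy)-2-methoxyphenyl]-5-ethoxy-3,6,8-trimethoxy-7-(propan-2-yloxy)-4H-chromen-4-one
Product: 22 2-(4,5-dihydroxy-2-methoxyphenyl)-5,7-dihydroxy-3,6,8-trimethoxy-4H-chromen-4-one (target)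
Conditions: BCl3 (excess), C6HMe5, CH2Cl2, −78 °C → rt; then MeOH, H2O
Reagents that add atoms: none
Why: Lewis-acid dealkylation with BCl3: the benzyl and isopropyl ethers cleave by ionisation (benzyl cations trapped by pentamethylbenzene, isopropyl by chloride), and the 5-ethoxy group is cleaved through the boron chelate with the C4 carbonyl. Aryl methyl ethers without such assistance should survive, and ring A has no free position for Friedel–Crafts alkylation.

## Compound list

1 | (Z)-1-bromo-2-ethoxyethene | CCO/C=C\Br | starting material
2 | 3,4-di(propan-2-yloxy)cyclobut-3-ene-1,2-dione | CC(C)OC1=C(OC(C)C)C(=O)C1=O | starting material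
3 | [(Z)-2-ethoxyethenyl]lithium | CCO/C=C\[Li] | intermediate
4 | lithium 1-[(Z)-2-ethoxyethenyl]-4-oxo-2,3-di(propan-2-yloxy)cyclobut-2-en-1-olate (racemic) | CCO/C=C\C1([O-])C(OC(C)C)=C(OC(C)C)C1=O.[Li+] | intermediate
5 | 4-[(Z)-2-ethoxyethenyl]-4-(methoxymethoxy)-2,3-di(propan-2-yloxy)cyclobut-2-en-1-one (racemic) | CCO/C=C\C1(OCOC)C(OC(C)C)=C(OC(C)C)C1=O | intermediate
6 | 4-[(Z)-2-ethoxyethenyl]-3-methoxy-4-(methoxymethoxy)-2-(propan-2-yloxy)cyclobut-2-en-1-one (racemic) | CCO/C=C\C1(OCOC)C(OC)=C(OC(C)C)C1=O | intermediate
7 | (3Z,5Z)-6-ethoxy-3-methoxy-4-(methoxymethoxy)-2-(propan-2-yloxy)hexa-1,3,5-trien-1-one | O=C=C(OC(C)C)/C(OC)=C(/OCOC)\C=C/OCC | intermediate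
8 | 6-ethoxy-3-methoxy-4-(methoxymethoxy)-2-(propan-2-yloxy)cyclohexa-2,4-dien-1-one (racemic) | CCOC1C=C(OCOC)C(OC)=C(OC(C)C)C1=O | intermediate
9 | 6-ethoxy-3-methoxy-4-(methoxymethoxy)-2-(propan-2-yloxy)phenol | CCOc1cc(OCOC)c(OC)c(OC(C)C)c1O | intermediate
10 | 1-ethoxy-2,4-dimethoxy-5-(methoxymethoxy)-3-(propan-2-yloxy)benzene | CCOc1cc(OCOC)c(OC)c(OC(C)C)c1OC | intermediate
11 | N,2-dimethoxy-N-methylacetamide | COCC(=O)N(C)OC | starting material
12 | [2-ethoxy-3,5-dimethoxy-6-(methoxymethoxy)-4-(propan-2-yloxy)phenyl]lithium | CCOc1c([Li])c(OCOC)c(OC)c(OC(C)C)c1OC | intermediate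
13 | 1-[2-ethoxy-3,5-dimethoxy-6-(methoxymethoxy)-4-(propan-2-yloxy)phenyl]-2-methoxyethan-1-one | CCOc1c(C(=O)COC)c(OCOC)c(OC)c(OC(C)C)c1OC | intermediate
14 | 1-[2-ethoxy-6-hydroxy-3,5-dimethoxy-4-(propan-2-yloxy)phenyl]-2-methoxyethan-1-one | CCOc1c(C(=O)COC)c(O)c(OC)c(OC(C)C)c1OC | intermediate
15 | 3,4-bis(benzyloxy)benzoic acid | OC(=O)c1ccc(OCc2ccccc2)c(OCc2ccccc2)c1 | starting material
16 | 4,5-bis(benzyloxy)-2-bromobenzoic acid | OC(=O)c1cc(OCc2ccccc2)c(OCc2ccccc2)cc1Br | intermediate
17 | 4,5-bis(benzyloxy)-2-methoxybenzoic acid | COc1cc(OCc2ccccc2)c(OCc2ccccc2)cc1C(=O)O | intermediate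
18 | 4,5-bis(benzyloxy)-2-methoxybenzoyl chloride | COc1cc(OCc2ccccc2)c(OCc2ccccc2)cc1C(Cl)=O | intermediate
19 | 3-ethoxy-4,6-dimethoxy-2-(methoxyacetyl)-5-(propan-2-yloxy)phenyl 4,5-bis(benzyloxy)-2-methoxybenzoate | CCOc1c(C(=O)COC)c(OC(=O)c2cc(OCc3ccccc3)c(OCc3ccccc3)cc2OC)c(OC)c(OC(C)C)c1OC | intermediate
20 | 1-[4,5-bis(benzyloxy)-2-methoxyphenyl]-3-[2-ethoxy-6-hydroxy-3,5-dimethoxy-4-(propan-2-yloxy)phenyl]-2-methoxypropane-1,3-dione (racemic, enolisable) | CCOc1c(C(=O)C(OC)C(=O)c2cc(OCc3ccccc3)c(OCc3ccccc3)cc2OC)c(O)c(OC)c(OC(C)C)c1OC | intermediate
21 | 2-[4,5-bis(benzyloxy)-2-methoxyphenyl]-5-ethoxy-3,6,8-trimethoxy-7-(propan-2-yloxy)-4H-chromen-4-one | CCOc1c(OC)c(OC(C)C)c(OC)c2oc(-c3cc(OCc4ccccc4)c(OCc4ccccc4)cc3OC)c(OC)c(=O)c12 | intermediate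
22 | 2-(4,5-dihydroxy-2-methoxyphenyl)-5,7-dihydroxy-3,6,8-trimethoxy-4H-chromen-4-one | COc1cc(O)c(O)cc1-c1oc2c(OC)c(O)c(OC)c(O)c2c(=O)c1OC | target

## Step count and least certain steps

Total: 10 steps. Longest linear sequence: 8 steps (1, 2, 3, 4, 5, 8, 9, 10); the ring B branch (steps 6 and 7) joins at step 8.

**Step 3 (key step).** The most likely failure is diversion of the dienylketene 7 before the six-electron closure. The bond must form at the oxygen-bearing vinyl carbon, whose cis ethoxy group points into the forming ring; if closure is slow, the ketene can dimerise or acylate the product phenol, and air can oxidise 9.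
Fallback (sets out from 2, returns at 10): the roles of the two ends are exchanged so that closure occurs at an unsubstituted vinyl terminus, the classical case. Compound 2 is transesterified in methanol (NaOMe cat.) to 3,4-dimethoxycyclobut-3-ene-1,2-dione F1, which can also be bought. (1-Ethoxyethenyl)lithium F2, made from ethyl vinyl ether and t-BuLi, adds to F1, and the alkoxide is methylated with MeOTf to give 4-(1-ethoxyethenyl)-2,3,4-trimethoxycyclobut-2-en-1-one F3. Exchange of the C3 methoxy group in propan-2-ol with catalytic NaOi-Pr should give 4-(1-ethoxyethenyl)-2,4-dimethoxy-3-(propan-2-yloxy)cyclobut-2-en-1-one F4. Heating F4 in toluene should open it to (3Z)-5-ethoxy-2,4-dimethoxy-3-(propan-2-yloxy)hexa-1,3,5-trien-1-one F5, which closes between the ketene carbon and the CH2 terminus to 5-ethoxy-2,4-dimethoxy-3-(propan-2-yloxy)cyclohexa-2,4-dien-1-one F6 and tautomerises to 5-ethoxy-2,4-dimethoxy-3-(propan-2-yloxy)phenol F7, whose one free hydroxyl is the future O1. MeOCH2Cl and i-Pr2NEt then convert F7 into 10. In this variant the ketene carbon becomes C8a and the O6 methyl comes from the triflate, so step 4 is bypassed as well.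

**Step 2.** The risk is attack of methoxide at the carbonyl carbon instead of C3, followed by strain-driven cleavage of the four-membered ring to an open-chain ester, or a sluggish exchange because C3 is flanked by the quaternary centre.
Fallback (sets out from 2, returns at 6): the alkoxy groups are differentiated before the addition and the regiochemistry is settled by separation. One equivalent of NaOMe in methanol at low temperature should convert 2 into 3-methoxy-4-(propan-2-yloxy)cyclobut-3-ene-1,2-dione F8. Addition of 3 and capping with MeOCH2Cl as in step 1 should give 6 together with its regioisomer 4-[(Z)-2-ethoxyethenyl]-2-methoxy-4-(methoxymethoxy)-3-(propan-2-yloxy)cyclobut-2-en-1-one F9, and chromatography delivers 6.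

**Step 5.** The risk is proton transfer from the α-methylene group of 11 to the hindered, doubly ortho-substituted aryllithium 12 in place of acyl transfer, which would return 10.
Fallback (sets out from 10, lithiated to 12 as in step 5; returns at 13): the two-carbon acyl unit is built from two non-enolisable one-carbon electrophiles. Quenching 12 with DMF should give 2-ethoxy-3,5-dimethoxy-6-(methoxymethoxy)-4-(propan-2-yloxy)benzaldehyde F10. Addition of (methoxymethyl)lithium F11, made from Bu3SnCH2OMe and n-BuLi, should give 1-[2-ethoxy-3,5-dimethoxy-6-(methoxymethoxy)-4-(propan-2-yloxy)phenyl]-2-methoxyethan-1-ol F12 (racemic). Oxidation with Dess–Martin periodinane gives 13, which is deprotected to 14 with methanolic HCl as before.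

**Step 10.** The risks are loss of a methyl ether next to a boron chelate (the C3 or C6 methoxy group) on long exposure, and Friedel–Crafts benzylation of ring B at C3' or C6' by benzyl cations that escape the scavenger.
Fallback (sets out from 21, returns at 22): the unmasking is split into two orthogonal stages so that no benzyl cation is ever formed and less Lewis acid is needed. Hydrogenolysis (H2, Pd/C, EtOAc/MeOH) should give 2-(4,5-dihydroxy-2-methoxyphenyl)-5-ethoxy-3,6,8-trimethoxy-7-(propan-2-yloxy)-4H-chromen-4-one F13. A chelation-controlled dealkylation with AlCl3 in CH2Cl2 at 0 °C then removes the isopropyl and the peri ethyl group to give 22.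

## Further compounds

F1 | step 3 | 3,4-dimethoxycyclobut-3-ene-1,2-dione | COC1=C(OC)C(=O)C1=O
F2 | step 3 | (1-ethoxyethenyl)lithium | [Li]C(=C)OCC
F3 | step 3 | 4-(1-ethoxyethenyl)-2,3,4-trimethoxycyclobut-2-en-1-one (racemic) | CCOC(=C)C1(OC)C(OC)=C(OC)C1=O
F4 | step 3 | 4-(1-ethoxyethenyl)-2,4-dimethoxy-3-(propan-2-yloxy)cyclobut-2-en-1-one (racemic) | CCOC(=C)C1(OC)C(OC(C)C)=C(OC)C1=O
F5 | step 3 | (3Z)-5-ethoxy-2,4-dimethoxy-3-(propan-2-yloxy)hexa-1,3,5-trien-1-one | O=C=C(OC)/C(OC(C)C)=C(/OC)C(=C)OCC
F6 | step 3 | 5-ethoxy-2,4-dimethoxy-3-(propan-2-yloxy)cyclohexa-2,4-dien-1-one | CCOC1=C(OC)C(OC(C)C)=C(OC)C(=O)C1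
F7 | step 3 | 5-ethoxy-2,4-dimethoxy-3-(propan-2-yloxy)phenol | CCOc1cc(O)c(OC)c(OC(C)C)c1OC
F8 | step 2 | 3-methoxy-4-(propan-2-yloxy)cyclobut-3-ene-1,2-dione | COC1=C(OC(C)C)C(=O)C1=O
F9 | step 2 | 4-[(Z)-2-ethoxyethenyl]-2-methoxy-4-(methoxymethoxy)-3-(propan-2-yloxy)cyclobut-2-en-1-one (racemic) | CCO/C=C\C1(OCOC)C(OC(C)C)=C(OC)C1=O
F10 | step 5 | 2-ethoxy-3,5-dimethoxy-6-(methoxymethoxy)-4-(propan-2-yloxy)benzaldehyde | CCOc1c(C=O)c(OCOC)c(OC)c(OC(C)C)c1OC
F11 | step 5 | (methoxymethyl)lithium | [Li]COC
F12 | step 5 | 1-[2-ethoxy-3,5-dimethoxy-6-(methoxymethoxy)-4-(propan-2-yloxy)phenyl]-2-methoxyethan-1-ol (racemic) | CCOc1c(C(O)COC)c(OCOC)c(OC)c(OC(C)C)c1OC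
F13 | step 10 | 2-(4,5-dihydroxy-2-methoxyphenyl)-5-ethoxy-3,6,8-trimethoxy-7-(propan-2-yloxy)-4H-chromen-4-one | CCOc1c(OC)c(OC(C)C)c(OC)c2oc(-c3cc(O)c(O)cc3OC)c(OC)c(=O)c12
A1 | alternative 1 | 5,7-bis(benzyloxy)-2-[4,5-bis(benzyloxy)-2-methoxyphenyl]-3,6,8-trimethoxy-4H-chromen-4-one | COc1cc(OCc2ccccc2)c(OCc2ccccc2)cc1-c1oc2c(OC)c(OCc3ccccc3)c(OC)c(OCc3ccccc3)c2c(=O)c1OC
A2 | alternative 1 | 5,7-bis(benzyloxy)-6,8-dimethoxy-2,2-dimethyl-4H-1,3-benzodioxin-4-one | CC1(C)OC(=O)c2c(OCc3ccccc3)c(OC)c(OCc3ccccc3)c(OC)c2O1
A3 | alternative 1 | 4-{1-[4,5-bis(benzyloxy)-2-methoxyphenyl]-2-methoxyethenyl}morpholine (alkene geometry not defined) | COC=C(N1CCOCC1)c1cc(OCc2ccccc2)c(OCc2ccccc2)cc1OC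
A4 | alternative 1 | 3,5-bis(benzyloxy)-2,4-dimethoxy-6-(oxomethylidene)cyclohexa-2,4-dien-1-one | O=C=C1C(=O)C(OC)=C(OCc2ccccc2)C(OC)=C1OCc1ccccc1
A5 | alternative 2 | methyl 2,4,6-trihydroxy-3,5-dimethoxybenzoate | COC(=O)c1c(O)c(OC)c(O)c(OC)c1O
A6 | alternative 2 | 1,4-dimethoxy-1,3-bis(trimethylsilyloxy)buta-1,3-diene (alkene geometry not defined) | COC=C(O[Si](C)(C)C)C=C(OC)O[Si](C)(C)C
A7 | alternative 2 | 2-methoxypropanedioyl dichloride | COC(C(=O)Cl)C(=O)Cl
A8 | alternative 3 | 2-[4,5-bis(benzyloxy)-2-methoxyphenyl]-5,7-dihydroxy-3,6,8-trimethoxy-4H-chromen-4-one | COc1cc(OCc2ccccc2)c(OCc2ccccc2)cc1-c1oc2c(OC)c(O)c(OC)c(O)c2c(=O)c1OC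
A9 | alternative 3 | 2,4-dimethoxybenzene-1,3,5-triol | COc1c(O)cc(O)c(OC)c1O
A10 | alternative 3 | ethyl 3-[4,5-bis(benzyloxy)-2-methoxyphenyl]-2-methoxy-3-oxopropanoate (racemic) | CCOC(=O)C(OC)C(=O)c1cc(OCc2ccccc2)c(OCc2ccccc2)cc1OC
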